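**Plan**

1. Locants used throughout: ring C1 (CH bearing the side chain), C5 (=C–CH3), C6 (=CH), C7 (CH, carbon arm of the lactone), C8 (CH–O), C9 (CH2), C10 (CH–CH3); side chain C2 (CH–O-angeloyl), C3, C4 (CH2OAc); lactone C11, C12 (C=O), C13 (=CH2); methyls C14 (on C10) and C15 (on C5).
2. Retrosynthesis: the two esters and C11=C13 are removed first, the lactone C12–O bond is opened to a C8/C12 1,4-diol, and C10–H/C14H3 is traced to a C10=C14 methylene. The cycloheptene is then cut at C8–C9 and C1–C10 into a vinylcyclopropane (C1=C5–C6, cyclopropane C6–C7–C8) and an alkyne (C9≡C10–C14).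
3. Enabling feature: the only ring olefin, C5=C6, lies exactly where a rhodium-catalysed vinylcyclopropane/alkyne (5+2) cycloaddition leaves its olefin. The adjacent sp3 ring carbons C7 and C8 carry the cis C–C and C–O bonds of the lactone, so they can be the cis-substituted carbons of a cyclopropane fused to a dioxepane that masks O8 and O12.
4. Helpers: the alkyne is tied to O2 through a CH2–Si(i-Pr)2–O tether whose CH2 is C14. After the cycloaddition, silicon is removed by Tamao–Fleming oxidation, the C9=C10 olefin is transposed reductively to C10=C14 and hydrogenated, and the acetonide is cleaved.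
5. Forward order: cyclopropane → alkyne → side chain C1–C4 (ynone, transfer hydrogenation, hydroalumination/iodination, methylation) → silicon tether → seven-membered ring and temporary oxasilinane ring in one step → γ-lactone → α-methylene → angelate and acetate.
6. Stereochemistry: C7/C8 from the asymmetric cyclopropanation (cis by the ring, retention in the cycloaddition); C2 from Noyori transfer hydrogenation; C1 from the (E)-olefin geometry and the suprafacial (5+2); C10 from hydrogenation directed by the C2 hydroxyl; the (Z)-ester comes from angelic acid.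

Key step: step 12

Assumption: one enantiomer of the tert-butyl-bis(oxazoline)/CuOTf catalyst is taken to give the (1S,7S,8S) exo cyclopropane ester; a calibration run settles the choice.

**Route**

Step 1
Reactants: 1 2,2-dimethyl-4,7-dihydro-1,3-dioxepine
Product: 2 2,2-dimethyl-4,5-dihydro-1,3-dioxepine
Conditions: KOt-Bu (cat.), DMSO, 25–60 °C
Reagents that add atoms: none
Why: Base-mediated allyl ether to enol ether isomerisation (1,3-prototropic shift) moves the olefin into conjugation with oxygen, and the ring fixes the cis enol ether that later becomes C7/C8.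

Step 2
Reactants: 2 2,2-dimethyl-4,5-dihydro-1,3-dioxepine; 3 ethyl diazoacetate
Product: 4 ethyl (1S,7S,8S)-3,3-dimethyl-2,4-dioxabicyclo[5.1.0]octane-8-carboxylate (exo ester)
Conditions: CuOTf·0.5C6H6 (1 mol%), 2,2′-(propane-2,2-diyl)bis(4-tert-butyl-4,5-dihydrooxazole) (1.2 mol%, the one enantiomer that gives 4), CH2Cl2, 0 °C to rt, slow addition of 3; minor endo isomer removed by chromatography
Reagents that add atoms: none
Why: Copper–bis(oxazoline) carbene-transfer cyclopropanation of a cyclic cis-enol ether, in which the ring enforces the cis relation of C8–O and the C7 arm, the ester goes exo (trans to both) and the ligand selects the enol ether face, setting C7 and C8.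

Step 3
Reactants: 4 ethyl (1S,7S,8S)-3,3-dimethyl-2,4-dioxabicyclo[5.1.0]octane-8-carboxylate
Product: 6 (1S,7S,8R)-8-ethynyl-3,3-dimethyl-2,4-dioxabicyclo[5.1.0]octane, via aldehyde 5 (not isolated)
Conditions: i-Bu2AlH, CH2Cl2, −78 °C; then MeOH, K2CO3, dimethyl (1-diazo-2-oxopropyl)phosphonate, −78 °C to rt
Reagents that add atoms: dimethyl (1-diazo-2-oxopropyl)phosphonate, COP(=O)(OC)C(=[N+]=[N-])C(C)=O
Why: One-pot half-reduction of the ester and Seyferth–Gilbert homologation with the Ohira–Bestmann reagent gives the terminal alkyne (C5≡C1) under basic conditions that spare the alkoxycyclopropane and the acetonide.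

Step 4
Reactants: 7 methyl 3-hydroxypropanoate
Product: 8 methyl 3-[(tert-butyldiphenylsilyl)oxy]propanoate
Conditions: t-BuPh2SiCl, imidazole, DMF, rt
Reagents that add atoms: tert-butyl(chloro)diphenylsilane, CC(C)(C)[Si](Cl)(c1ccccc1)c1ccccc1
Why: Standard imidazole-promoted silylation of a primary alcohol gives an O4 protecting group that survives hydride, organometallic, fluoride-buffered peroxide and mild acid steps.

Step 5
Reactants: 8 methyl 3-[(tert-butyldiphenylsilyl)oxy]propanoate
Product: 9 3-[(tert-butyldiphenylsilyl)oxy]-N-methoxy-N-methylpropanamide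
Conditions: MeNH(OMe)·HCl, i-PrMgCl, THF, −20 °C
Reagents that add atoms: N,O-dimethylhydroxylamine hydrochloride, CNOC.Cl
Why: Weinreb amide formation by aminolysis of the ester with the chloromagnesium amide of N,O-dimethylhydroxylamine.

Step 6
Reactants: 6 (1S,7S,8R)-8-ethynyl-3,3-dimethyl-2,4-dioxabicyclo[5.1.0]octane; 9 3-[(tert-butyldiphenylsilyl)oxy]-N-methoxy-N-methylpropanamide
Product: 11 5-[(tert-butyldiphenylsilyl)oxy]-1-[exo-(1S,7S)-3,3-dimethyl-2,4-dioxabicyclo[5.1.0]octan-8-yl]pent-1-yn-3-one, via lithium acetylide 10 (not isolated)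
Conditions: n-BuLi, THF, −78 °C; then 9, −78 to 0 °C
Reagents that add atoms: none
Why: Acylation of a lithium acetylide by a Weinreb amide stops at the ynone because the chelated tetrahedral intermediate survives until work-up, joining C1 to C2.

Step 7
Reactants: 11 ynone
Product: 12 (3S)-5-[(tert-butyldiphenylsilyl)oxy]-1-[exo-(1S,7S)-3,3-dimethyl-2,4-dioxabicyclo[5.1.0]octan-8-yl]pent-1-yn-3-ol
Conditions: RuCl[(S,S)-TsDPEN](p-cymene) (2 mol%), i-PrOH, rt
Reagents that add atoms: none
Why: Noyori asymmetric transfer hydrogenation of an alkynyl ketone, in which the (S,S) catalyst treats the alkynyl group as the π-substituent and gives the (S)-carbinol, sets C2 under reagent control.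

Step 8
Reactants: 12 (S)-propargylic alcohol
Product: 14 (1Z,3S)-5-[(tert-butyldiphenylsilyl)oxy]-1-iodo-1-[exo-(1S,7S)-3,3-dimethyl-2,4-dioxabicyclo[5.1.0]octan-8-yl]pent-1-en-3-ol, via cyclic alkenylaluminate 13 (not isolated)
Conditions: NaAlH2(OCH2CH2OMe)2, THF, 0 °C to rt; then I2, THF, −78 to 0 °C
Reagents that add atoms: iodine, II
Why: Hydroxyl-directed trans-hydroalumination of the propargylic alcohol places aluminium on the distal carbon C5 in a five-membered alkoxyaluminate, and iodinolysis with retention gives the (Z)-γ-iodo allylic alcohol.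

Step 9
Reactants: 14 (Z)-vinyl iodide
Product: 15 (3S,4E)-1-[(tert-butyldiphenylsilyl)oxy]-5-[exo-(1S,7S)-3,3-dimethyl-2,4-dioxabicyclo[5.1.0]octan-8-yl]hex-4-en-3-ol
Conditions: MeZnCl, Pd(PPh3)4 (5 mol%), THF, rt to 50 °C
Reagents that add atoms: methylzinc chloride, C[Zn]Cl
Why: Negishi cross-coupling replaces iodine by the C15 methyl with retention of olefin geometry, giving the (E)-trisubstituted olefin (cyclopropyl trans to C2) that later fixes C1.

Step 10
Reactants: 16 propargyl bromide; 17 dichlorodiisopropylsilane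
Product: 19 chloro(diisopropyl)(prop-2-yn-1-yl)silane, via allenylmagnesium bromide 18 (not isolated)
Conditions: Mg, HgCl2 (cat.), Et2O, 0 °C; then added to i-Pr2SiCl2 (excess), −78 °C to rt; distillation
Reagents that add atoms: none
Why: The Grignard reagent of propargyl bromide reacts with the chlorosilane by SE2′ substitution to give the propargylsilane, and excess dichlorosilane keeps the reaction at monosubstitution.

Step 11
Reactants: 15 (E)-allylic alcohol; 19 chloro(diisopropyl)(prop-2-yn-1-yl)silane
Product: 20 diisopropyl(prop-2-yn-1-yl)silyl ether of 15 (silicon on O2)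
Conditions: imidazole, DMAP (cat.), DMF, rt to 40 °C; chromatography on Et3N-deactivated silica
Reagents that add atoms: none
Why: Nucleophilic substitution at silicon (silyl ether formation) installs the temporary O2–Si–C14 tether that holds the alkyne next to the vinyl terminus C1.

Step 12
Reactants: 20 tethered alkyne–vinylcyclopropane
Product: 21 tricyclic cycloadduct: cyclohepta-1,4-diene (C5=C6 and C9=C10) fused at C7/C8 to the dioxepane acetonide and at C1/C10 to a 2,2-diisopropyl-1,2-oxasilinane (O2–Si–C14)
Conditions: [Rh(CO)2Cl]2 (5 mol%), 1,2-dichloroethane (0.01 M), 80 °C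
Reagents that add atoms: none
Why: Proposed new method: monovalent rhodium is expected to coordinate the vinylcyclopropane, insert into the allylic cyclopropane bond C6–C8 to give a σ-alkyl/π-allyl rhodacyclohexene, insert the tethered alkyne into the Rh–C1 bond (forming C1–C10) and close the seven-membered ring by C8–C9 reductive elimination; the closest known reaction type is the rhodium-catalysed intramolecular (5+2) cycloaddition of alkyne-tethered vinylcyclopropanes, established for three- and four-atom tethers and for 2-substituted and ring-fused cyclopropanes, while temporary silicon tethers are known in rhodium-catalysed (2+2+2) and (4+2+2) reactions, so that the untested elements are the O–Si–CH2 tether and an oxygen-bearing cyclopropane carbon as the migrating terminus. Two rings close: the oxasilinane by 6-exo-dig carbometalation of the alkyne onto C1, and the cycloheptadiene by C(sp3)–C(sp2) reductive elimination from the eight-membered rhodacycle. The only new stereocentre, C1, is set by the (E)-olefin geometry and by bonding of both termini on the rhodium-bound face, which places the C2 branch cis to the two cyclopropane substituents that were trans to the vinyl group (C8–O and the C7 arm), while C8 keeps its configuration through retentive oxidative addition and reductive elimination and C7 is untouched. The step needs cleavage of C6–C8 and not of C6–C7: both bonds are equally substituted and both substituents are trans to the vinyl group, so the choice is electronic, and the α-oxygen weakens C6–C8 and stabilises the Rh–C8 bond, in line with the tendency of [Rh(CO)2Cl]2 to open the weaker cyclopropane bond. High dilution and the two isopropyl groups on silicon should favour ring closure over alkyne oligomerisation.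

Step 13
Reactants: 21 cycloadduct
Product: 22 allylic diol: C14 hydroxymethyl on C10 (C9=C10 retained) and free C2 hydroxyl, acetonide and silyl ether intact
Conditions: H2O2 (30% aq.), KF, KHCO3, THF–MeOH, 40 °C
Reagents that add atoms: hydrogen peroxide, OO
Why: Tamao–Fleming oxidation of the alkoxy(allyl)silane, in which peroxide attacks fluoride-activated silicon and C14 migrates to oxygen without allylic transposition, removes the tether and frees both the C14 and C2 hydroxyls.

Step 14
Reactants: 22 allylic diol
Product: 25 exocyclic methylene alcohol (C10=C14, C9 now CH2, free C2 hydroxyl), via sulfonylhydrazine 23 (not isolated), via allylic diazene 24 (not isolated)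
Conditions: 2-nitrobenzenesulfonylhydrazide, PPh3, diethyl azodicarboxylate, THF, −30 °C to rt
Reagents that add atoms: none
Why: Reductive 1,3-transposition of an allylic alcohol: Mitsunobu displacement of the primary allylic hydroxyl by the sulfonylhydrazide, loss of sulfinic acid and retro-ene loss of dinitrogen from the monoalkyl diazene deliver hydrogen to C9 and move the olefin to C10=C14 without touching the allylic C8–O bond, the hindered secondary C2 hydroxyl being expected to stay out of the Mitsunobu step at low temperature.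

Step 15
Reactants: 25 exocyclic methylene alcohol
Product: 27 triol (C2, C8 and C12 hydroxyls, C10 methyl, C5=C6 retained), via ketal alcohol 26 (not isolated)
Conditions: H2 (1 atm), [Ir(cod)(PCy3)(py)]PF6 (3 mol%), CH2Cl2, 0 °C, stopped after one equivalent; then pyridinium p-toluenesulfonate, MeOH, rt
Reagents that add atoms: none
Why: Hydroxyl-directed homogeneous hydrogenation, in which iridium bound to the C2 hydroxyl adds hydrogen to the 1,1-disubstituted exocyclic olefin from the face of the C1–C2 bond and so sets C10 with the methyl trans to the side chain while the trisubstituted C5=C6 olefin reacts far more slowly, followed by acid-catalysed transketalisation that frees the 1,4-diol.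

Step 16
Reactants: 27 triol
Product: 29 cis-fused hydroxy γ-lactone (C12 carbonyl, O on C8, free C2 hydroxyl), via lactol 28 (not isolated)
Conditions: TEMPO (20 mol%), PhI(OAc)2, CH2Cl2, rt
Reagents that add atoms: none
Why: TEMPO/PhI(OAc)2 oxidative lactonisation oxidises the primary C12 alcohol selectively, the aldehyde is trapped by the C8 hydroxyl as a five-membered lactol and oxidised on to the lactone, and the secondary C2 hydroxyl is left alone by this oxoammonium system.

Step 17
Reactants: 29 hydroxy lactone
Product: 32 α-methylene hydroxy lactone, via Mannich base 30 (not isolated), via ammonium iodide 31 (not isolated)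
Conditions: LiN(i-Pr)2 (2.3 equiv), THF, −78 °C; CH2=NMe2+ I−, −78 °C to rt; then MeI, MeOH, rt; then NaHCO3 (aq.), CH2Cl2
Reagents that add atoms: N,N-dimethylmethyleneiminium iodide, C=[N+](C)C.[I-]
Why: α-Methylenation by Mannich reaction of the lactone lithium enolate with Eschenmoser's salt, N-methylation and base-induced β-elimination of trimethylamine, with the C2 alkoxide carried as a spectator and the transient C11 stereocentre destroyed.

Step 18
Reactants: 32 α-methylene hydroxy lactone; 33 angelic acid
Product: 35 C2 angelate (O4 still silylated), via mixed anhydride 34 (not isolated)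
Conditions: 2,4,6-trichlorobenzoyl chloride, Et3N, toluene, rt; then 32, toluene, 80 °C
Reagents that add atoms: none
Why: Yamaguchi-type esterification through the mixed 2,4,6-trichlorobenzoic anhydride of angelic acid, a protocol suited to hindered secondary alcohols and chosen to avoid Z to E isomerisation to the tiglate.

Step 19
Reactants: 35 angelate silyl ether
Product: 36 primary alcohol at C4
Conditions: HF·pyridine, THF–pyridine, 0 °C to rt
Reagents that add atoms: none
Why: Buffered fluoride cleavage of the silyl ether spares the α-methylene lactone and the angelate.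

Step 20
Reactants: 36 primary alcohol
Product: 37 CNP0163960.1
Conditions: Ac2O, pyridine, DMAP (cat.), CH2Cl2, 0 °C
Reagents that add atoms: acetic anhydride, CC(=O)OC(C)=O
Why: DMAP-catalysed acetylation of the primary C4 hydroxyl completes the target without touching the existing stereocentres.

**Compound list**

1 | 2,2-dimethyl-4,7-dihydro-1,3-dioxepine | CC1(C)OCC=CCO1 | starting material
2 | 2,2-dimethyl-4,5-dihydro-1,3-dioxepine | CC1(C)OCCC=CO1 | intermediate
3 | ethyl diazoacetate | CCOC(=O)C=[N+]=[N-] | starting material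
4 | ethyl (1S,7S,8S)-3,3-dimethyl-2,4-dioxabicyclo[5.1.0]octane-8-carboxylate (exo) | CCOC(=O)[C@H]1[C@@H]2CCOC(C)(C)O[C@H]12 | intermediate
5 | (1S,7S,8S)-3,3-dimethyl-2,4-dioxabicyclo[5.1.0]octane-8-carbaldehyde (exo) | O=C[C@H]1[C@@H]2CCOC(C)(C)O[C@H]12 | intermediate
6 | (1S,7S,8R)-8-ethynyl-3,3-dimethyl-2,4-dioxabicyclo[5.1.0]octane (exo) | C#C[C@H]1[C@@H]2CCOC(C)(C)O[C@H]12 | intermediate
7 | methyl 3-hydroxypropanoate | COC(=O)CCO | starting material
8 | methyl 3-[(tert-butyldiphenylsilyl)oxy]propanoate | COC(=O)CCO[Si](c1ccccc1)(c1ccccc1)C(C)(C)C | intermediate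
9 | 3-[(tert-butyldiphenylsilyl)oxy]-N-methoxy-N-methylpropanamide | CON(C)C(=O)CCO[Si](c1ccccc1)(c1ccccc1)C(C)(C)C | intermediate
10 | lithium acetylide of 6 | [Li]C#C[C@H]1[C@@H]2CCOC(C)(C)O[C@H]12 | intermediate
11 | 5-[(tert-butyldiphenylsilyl)oxy]-1-[exo-(1S,7S)-3,3-dimethyl-2,4-dioxabicyclo[5.1.0]octan-8-yl]pent-1-yn-3-one | O=C(CCO[Si](c3ccccc3)(c4ccccc4)C(C)(C)C)C#C[C@H]1[C@@H]2CCOC(C)(C)O[C@H]12 | intermediate
12 | (3S)-5-[(tert-butyldiphenylsilyl)oxy]-1-[exo-(1S,7S)-3,3-dimethyl-2,4-dioxabicyclo[5.1.0]octan-8-yl]pent-1-yn-3-ol | O[C@@H](CCO[Si](c3ccccc3)(c4ccccc4)C(C)(C)C)C#C[C@H]1[C@@H]2CCOC(C)(C)O[C@H]12 | intermediate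
13 | sodium salt of the cyclic alkenyl alkoxyaluminate (Al bound to C5 and O2, two 2-methoxyethoxy ligands) | [Na+].COCCO[Al-]1(OCCOC)O[C@@H](CCO[Si](c3ccccc3)(c4ccccc4)C(C)(C)C)C=C1[C@H]5[C@@H]6CCOC(C)(C)O[C@H]56 | intermediate
14 | (1Z,3S)-5-[(tert-butyldiphenylsilyl)oxy]-1-iodo-1-[exo-(1S,7S)-3,3-dimethyl-2,4-dioxabicyclo[5.1.0]octan-8-yl]pent-1-en-3-ol | O[C@@H](CCO[Si](c3ccccc3)(c4ccccc4)C(C)(C)C)/C=C(\I)[C@H]1[C@@H]2CCOC(C)(C)O[C@H]12 | intermediate
15 | (3S,4E)-1-[(tert-butyldiphenylsilyl)oxy]-5-[exo-(1S,7S)-3,3-dimethyl-2,4-dioxabicyclo[5.1.0]octan-8-yl]hex-4-en-3-ol | O[C@@H](CCO[Si](c3ccccc3)(c4ccccc4)C(C)(C)C)/C=C(\C)[C@H]1[C@@H]2CCOC(C)(C)O[C@H]12 | intermediate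
16 | propargyl bromide (3-bromoprop-1-yne) | C#CCBr | starting material
17 | dichlorodiisopropylsilane | CC(C)[Si](Cl)(Cl)C(C)C | starting material
18 | allenylmagnesium bromide (Grignard reagent of propargyl bromide) | C=C=C[Mg]Br | intermediate
19 | chloro(diisopropyl)(prop-2-yn-1-yl)silane | C#CC[Si](Cl)(C(C)C)C(C)C | intermediate
20 | diisopropyl(prop-2-yn-1-yl)silyl ether of 15 (silicon on O2) | C#CC[Si](C(C)C)(C(C)C)O[C@@H](CCO[Si](c3ccccc3)(c4ccccc4)C(C)(C)C)/C=C(\C)[C@H]1[C@@H]2CCOC(C)(C)O[C@H]12 | intermediate
21 | (5+2) cycloadduct: cyclohepta-1,4-diene fused to the dioxepane acetonide (C7/C8) and to the 2,2-diisopropyl-1,2-oxasilinane (C1/C10), C2 bearing the 2-(silyloxy)ethyl group | CC1(C)OCC[C@H]2C=C(C)[C@@H]3C(=C[C@H]2O1)C[Si](C(C)C)(C(C)C)O[C@H]3CCO[Si](c4ccccc4)(c5ccccc5)C(C)(C)C | intermediate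
22 | allylic diol (C14–OH on C10 of the C9=C10 olefin, C2–OH), acetonide intact | CC1(C)OCC[C@H]2C=C(C)[C@@H]([C@@H](O)CCO[Si](c3ccccc3)(c4ccccc4)C(C)(C)C)C(CO)=C[C@H]2O1 | intermediate
23 | N-allyl-N-(2-nitrobenzenesulfonyl)hydrazine at C14 | CC1(C)OCC[C@H]2C=C(C)[C@@H]([C@@H](O)CCO[Si](c3ccccc3)(c4ccccc4)C(C)(C)C)C(CN(N)S(=O)(=O)c5ccccc5[N+](=O)[O-])=C[C@H]2O1 | intermediate
24 | allylic monoalkyl diazene at C14 | CC1(C)OCC[C@H]2C=C(C)[C@@H]([C@@H](O)CCO[Si](c3ccccc3)(c4ccccc4)C(C)(C)C)C(CN=N)=C[C@H]2O1 | intermediate
25 | exocyclic methylene alcohol (C10=C14, C2–OH), acetonide intact | CC1(C)OCC[C@H]2C=C(C)[C@@H]([C@@H](O)CCO[Si](c3ccccc3)(c4ccccc4)C(C)(C)C)C(=C)C[C@H]2O1 | intermediate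
26 | C10-methyl ketal alcohol (C2–OH), acetonide intact | CC1(C)OCC[C@H]2C=C(C)[C@@H]([C@@H](O)CCO[Si](c3ccccc3)(c4ccccc4)C(C)(C)C)[C@H](C)C[C@H]2O1 | intermediate
27 | triol (C2–OH, C8–OH, C12–OH), O4 silylated | OCC[C@H]1C=C(C)[C@@H]([C@@H](O)CCO[Si](c2ccccc2)(c3ccccc3)C(C)(C)C)[C@H](C)C[C@H]1O | intermediate
28 | cis-fused lactol (C12 hemiacetal with O8), mixture at C12 | OC1C[C@H]2C=C(C)[C@@H]([C@@H](O)CCO[Si](c3ccccc3)(c4ccccc4)C(C)(C)C)[C@H](C)C[C@H]2O1 | intermediate
29 | cis-fused hydroxy γ-lactone | O=C1C[C@H]2C=C(C)[C@@H]([C@@H](O)CCO[Si](c3ccccc3)(c4ccccc4)C(C)(C)C)[C@H](C)C[C@H]2O1 | intermediate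
30 | α-(dimethylaminomethyl) lactone (Mannich base, mixture at C11) | CN(C)CC1[C@H]2C=C(C)[C@@H]([C@@H](O)CCO[Si](c3ccccc3)(c4ccccc4)C(C)(C)C)[C@H](C)C[C@H]2OC1=O | intermediate
31 | α-(trimethylammoniomethyl) lactone iodide | C[N+](C)(C)CC1[C@H]2C=C(C)[C@@H]([C@@H](O)CCO[Si](c3ccccc3)(c4ccccc4)C(C)(C)C)[C@H](C)C[C@H]2OC1=O.[I-] | intermediate
32 | α-methylene hydroxy lactone (C2–OH, O4 silylated) | C=C1[C@H]2C=C(C)[C@@H]([C@@H](O)CCO[Si](c3ccccc3)(c4ccccc4)C(C)(C)C)[C@H](C)C[C@H]2OC1=O | intermediate
33 | angelic acid, (Z)-2-methylbut-2-enoic acid | C/C=C(/C)C(=O)O | starting material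
34 | angelic 2,4,6-trichlorobenzoic mixed anhydride | C/C=C(/C)C(=O)OC(=O)c1c(Cl)cc(Cl)cc1Cl | intermediate
35 | C2 angelate of 32 (O4 silylated) | C=C1[C@H]2C=C(C)[C@@H]([C@@H](OC(=O)/C(C)=C\C)CCO[Si](c3ccccc3)(c4ccccc4)C(C)(C)C)[C@H](C)C[C@H]2OC1=O | intermediate
36 | C2 angelate with free C4 hydroxyl | C=C1[C@H]2C=C(C)[C@@H]([C@@H](OC(=O)/C(C)=C\C)CCO)[C@H](C)C[C@H]2OC1=O | intermediate
37 | CNP0163960.1 (1S,2S,7R,8R,10R in the locants above) | C=C1C(=O)O[C@@H]2C[C@@H](C)[C@H]([C@H](CCOC(C)=O)OC(=O)/C(C)=C\C)C(C)=C[C@H]12 | target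

**Count and risks**

Total step count: 20. Longest linear sequence: 17 steps (steps 1–3, 6–9, 11–20).

Steps most likely to fail:

1. Step 12 (bears the label). Closure through the long Si–O and Si–C bonds of the six-membered tether ring may be too slow, so that alkyne oligomerisation or isomerisation of the propargylsilane takes over. The second uncertainty, insertion of rhodium into C6–C7 instead of C6–C8, does not depend on the tether and would be probed in the fallback series by a change of catalyst metal. The fallback uses reaction types of known class only, although the ring-opening regiochemistry of the oxygen-bearing cyclopropane remains untested there too. It sets out from 15 and comes back at 27.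
   - O-alkylation of 15 with NaH and 16 in THF should give the propargyl ether F1.
   - [Rh(CO)2Cl]2 in 1,2-dichloroethane should give the 3-alkylidene-tetrahydrofuran cycloadduct F2; the ether-tethered 1,6-enyne is the substrate class on which this cycloaddition is best documented.
   - Hydrogenolysis of the primary allylic C14–O bond with Pd(PPh3)4, ZnCl2 and polymethylhydrosiloxane should give the endocyclic olefin alcohol F3 (C9=C10 with the C10 methyl, free C2 hydroxyl); any exocyclic isomer formed is 25 itself.
   - Pyridinium p-toluenesulfonate in MeOH should give the triol F4.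
   - Hydrogenation with [Ir(cod)(PCy3)(py)]PF6, directed by the allylic C8 and homoallylic C2 hydroxyls, should reduce C9=C10 to give 27; stopping before the C5=C6 olefin reacts is the weak point of this sequence.

2. Step 14. Under Mitsunobu activation the C2 hydroxyl may displace the activated C14 oxygen intramolecularly (cyclodehydration of the 1,4-diol to the alkylidene-tetrahydrofuran) faster than the sulfonylhydrazide does. The fallback avoids activation of the C14–O bond. It sets out from 22 and comes back at 25.
   - MnO2 in CH2Cl2 should oxidise only the primary allylic alcohol to the enal F5.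
   - Condensation with p-toluenesulfonylhydrazide in EtOH should give the tosylhydrazone F6.
   - Catecholborane in CHCl3 should reduce it to the N-allyl-N′-tosylhydrazine F7 (as its N-boryl derivative).
   - NaOAc·3H2O at 60 °C should expel the sulfinate to give the same diazene 24, which loses dinitrogen with olefin transposition to 25.

3. Step 2. Carbene transfer to this particular enol ether may show insufficient facial or exo selectivity, and the donor–acceptor cyclopropane may open under Lewis acid. The fallback gives up catalyst control of the cyclopropane and resolves at a later stage. It sets out from 2 and comes back at 12.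
   - Cyclopropanation of 2 with 3 under Rh2(OAc)4 should give the racemic exo ester, that is 4 together with its enantiomer F8.
   - The racemate is taken through steps 3 and 6 unchanged, which adds the enantiomeric aldehyde F9, the enantiomeric alkyne F10, its lithium acetylide F11 and the enantiomeric ynone F12.
   - The catalyst-controlled transfer hydrogenation of step 7 then sets C2 as (S) in both series and gives 12 together with its diastereomer F13, which is removed by chromatography (preparative HPLC if needed); this separation of remote stereocentres across the alkyne is the weak point of the fallback.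

Further compounds

F1 | step 12 | propargyl ether of 15 (O2–CH2–C≡CH) | C#CCO[C@@H](CCO[Si](c3ccccc3)(c4ccccc4)C(C)(C)C)/C=C(\C)[C@H]1[C@@H]2CCOC(C)(C)O[C@H]12
F2 | step 12 | ether-tethered (5+2) cycloadduct (3-alkylidene-tetrahydrofuran O2–C14 fused at C1/C10) | CC1(C)OCC[C@H]2C=C(C)[C@@H]3C(=C[C@H]2O1)CO[C@H]3CCO[Si](c4ccccc4)(c5ccccc5)C(C)(C)C
F3 | step 12 | ketal alcohol with endocyclic C9=C10 olefin and C10 methyl | CC1(C)OCC[C@H]2C=C(C)[C@@H]([C@@H](O)CCO[Si](c3ccccc3)(c4ccccc4)C(C)(C)C)C(C)=C[C@H]2O1
F4 | step 12 | triol with endocyclic C9=C10 olefin | OCC[C@H]1C=C(C)[C@@H]([C@@H](O)CCO[Si](c2ccccc2)(c3ccccc3)C(C)(C)C)C(C)=C[C@H]1O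
F5 | step 14 | enal (C14 aldehyde on the C9=C10 olefin) | CC1(C)OCC[C@H]2C=C(C)[C@@H]([C@@H](O)CCO[Si](c3ccccc3)(c4ccccc4)C(C)(C)C)C(C=O)=C[C@H]2O1
F6 | step 14 | tosylhydrazone of F5 | CC1(C)OCC[C@H]2C=C(C)[C@@H]([C@@H](O)CCO[Si](c3ccccc3)(c4ccccc4)C(C)(C)C)C(C=NNS(=O)(=O)c5ccc(C)cc5)=C[C@H]2O1
F7 | step 14 | N-allyl-N′-tosylhydrazine at C14 | CC1(C)OCC[C@H]2C=C(C)[C@@H]([C@@H](O)CCO[Si](c3ccccc3)(c4ccccc4)C(C)(C)C)C(CNNS(=O)(=O)c5ccc(C)cc5)=C[C@H]2O1
F8 | step 2 | enantiomer of 4 | CCOC(=O)[C@@H]1[C@H]2CCOC(C)(C)O[C@@H]12
F9 | step 2 | enantiomer of 5 | O=C[C@@H]1[C@H]2CCOC(C)(C)O[C@@H]12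
F10 | step 2 | enantiomer of 6 | C#C[C@@H]1[C@H]2CCOC(C)(C)O[C@@H]12
F11 | step 2 | enantiomer of 10 | [Li]C#C[C@@H]1[C@H]2CCOC(C)(C)O[C@@H]12
F12 | step 2 | enantiomer of 11 | O=C(CCO[Si](c3ccccc3)(c4ccccc4)C(C)(C)C)C#C[C@@H]1[C@H]2CCOC(C)(C)O[C@@H]12
F13 | step 2 | diastereomer of 12 ((3S)-carbinol on the enantiomeric cyclopropane) | O[C@@H](CCO[Si](c3ccccc3)(c4ccccc4)C(C)(C)C)C#C[C@@H]1[C@H]2CCOC(C)(C)O[C@@H]12
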